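The ten-membered carbocycle comes from anionic oxy-Cope ring expansion of a 1,2-divinylcyclohexanol, which leaves an E C6=C7 alkene next to the C8 oxygen (germacrane numbering, C1 = ketone carbon). The γ-lactone (ring B) is annulated onto that alkene in one oxidative radical operation that exploits the 1,3-relation of O8 and C11 about C7: a hydrogen malonate hung on O8 gives, with Mn(OAc)3, a C11 radical that closes a temporary five-membered lactone (ring A) onto C7, and its free carboxyl then captures C6, so C11–C7 and O–C6 form syn across the alkene. The precursor is the C8 hydrogen malonate of an E-cyclodecenone; ring A is later excised as CO2 during methylenation.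

Key step: step 14

Remark (numbering): C1 ketone carbon, C2, C3 (CH–O), C4 (CH–CH3), C5, C6 (lactone O–CH), C7 (ring-fusion CH), C8 (ester CH–O), C9, C10 (quaternary C–O); C11, C12, C13 are the lactone α-carbon, carbonyl carbon and exocyclic CH2. Ring A is the temporary lactone on O8, ring B the lactone of the target.

Remark (assumption): racemic 4 is resolved enzymatically, the (1R) enantiomer being the one that is acetylated; the SMILES given for racemic 4 shows the enantiomer that is carried on.

**Step 1**
Reactants: 1 2-methylanisole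
Product: 3 6-methylcyclohex-3-en-1-one (racemic), via 1-methoxy-2-methylcyclohexa-1,4-diene 2 (not isolated)
Conditions: Li, NH3 (l), t-BuOH, THF, −78 to −33 °C; then (CO2H)2, MeOH/H2O, rt
Reagents that add atoms: water (O)
Why: Birch reduction keeps both donor-substituted carbons sp2 and mild enol-ether hydrolysis should stop at the β,γ-unsaturated ketone; the methyl-bearing center is racemic here.

**Step 2**
Reactants: 3 6-methylcyclohex-3-en-1-one
Product: 4 cis-6-methylcyclohex-3-en-1-ol (racemic)
Conditions: LiBH(s-Bu)3, THF, −78 °C; aq. NH4Cl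
Reagents that add atoms: none
Why: Hydride reduction with a bulky borohydride should attack the 2-methylcyclohexanone-type carbonyl equatorially, giving the axial alcohol cis to the methyl group.

**Step 3**
Reactants: 4 cis-6-methylcyclohex-3-en-1-ol (racemic)
Product: 5 (1S,6R)-6-methylcyclohex-3-en-1-ol (unreacted enantiomer)
Conditions: Burkholderia cepacia lipase, vinyl acetate, t-BuOMe, 30 °C, run past half conversion
Reagents that add atoms: none
Why: Lipase-catalysed kinetic resolution by transesterification should acetylate the (1R) enantiomer (Kazlauskas rule) and leave the (1S,6R) alcohol in high enantiomeric purity.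

**Step 4**
Reactants: 5 (1S,6R)-6-methylcyclohex-3-en-1-ol
Product: 6 all-cis epoxy alcohol (4-methyl-7-oxabicyclo[4.1.0]heptan-3-ol)
Conditions: VO(acac)2 (2 mol%), t-BuOOH, CH2Cl2, 0 °C to rt
Reagents that add atoms: tert-butyl hydroperoxide (CC(C)(C)OO)
Why: Hydroxyl-directed vanadium-catalysed epoxidation of the homoallylic alcohol should deliver oxygen to the alkene face cis to the hydroxyl, setting both epoxide carbons.

**Step 5**
Reactants: 6 all-cis epoxy alcohol
Product: 7 all-cis MOM-protected epoxide
Conditions: MOMCl, i-Pr2NEt, CH2Cl2, 0 °C to rt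
Reagents that add atoms: chloromethyl methyl ether (COCCl)
Why: O-alkylation (acetal ether formation) of the only hydroxyl touches no stereocenter and installs an ether that can chelate in step 7.

**Step 6**
Reactants: 8 4-methoxybenzyl alcohol; 9 trichloroethylene
Product: 10 4-methoxybenzyl (E)-1,2-dichlorovinyl ether
Conditions: KH, THF, 0 °C; then Cl2C=CHCl, −50 °C to rt
Reagents that add atoms: none
Why: Base-mediated elimination to dichloroacetylene and anti addition of the alkoxide is the standard entry to (E)-1,2-dichlorovinyl ethers, the precursors of alkoxyacetylides.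

**Step 7**
Reactants: 7 all-cis MOM-protected epoxide; 10 4-methoxybenzyl (E)-1,2-dichlorovinyl ether
Product: 13 trans-2-(alkoxyethynyl)cyclohexanol, via lithium alkoxyacetylide 11 (not isolated), via diethyl(alkoxyethynyl)alane 12 (not isolated)
Conditions: 10, n-BuLi (2.2 equiv), Et2O, −78 to −40 °C; Et2AlCl, toluene, −40 to 0 °C; then 7, 0 °C to rt; aq. KNaC4H4O6
Reagents that add atoms: none
Why: Epoxide opening by an alkynylalane chelated between the epoxide oxygen and the cis MOM ether should proceed trans-diaxially (Fürst–Plattner) at the distal epoxide carbon with inversion, placing the alkynyl group (future C7) trans to the methyl group.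

**Step 8**
Reactants: 13 trans-2-(alkoxyethynyl)cyclohexanol
Product: 14 (E)-enol ether alcohol
Conditions: LiAlH4, THF, 0 to 40 °C; aq. KNaC4H4O6
Reagents that add atoms: none
Why: Alkoxide-directed trans-hydroalumination of the alkynyl ether and protonolysis should give the (E)-enol ether.

**Step 9**
Reactants: 14 (E)-enol ether alcohol
Product: 15 2-[(E)-2-(4-methoxybenzyloxy)vinyl]cyclohexanone
Conditions: Dess–Martin periodinane, NaHCO3, CH2Cl2, 0 °C; used without chromatography
Reagents that add atoms: none
Why: Dess–Martin oxidation under buffered, base-free conditions should give the ketone without epimerizing the α-stereocenter or hydrolysing the enol ether.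

**Step 10**
Reactants: 15 2-[(E)-2-(4-methoxybenzyloxy)vinyl]cyclohexanone
Product: 16 trans-1,2-dialkenylcyclohexanol
Conditions: CH2=C(CH3)MgBr, CeCl3, THF, −78 °C
Reagents that add atoms: isopropenylmagnesium bromide (C=C(C)[Mg]Br)
Why: 1,2-Addition of the weakly basic organocerium reagent should occur anti to the α-side chain, so the new tertiary center carries isopropenyl trans to the alkoxyvinyl group.

**Step 11**
Reactants: 16 trans-1,2-dialkenylcyclohexanol
Product: 18 C10-hydroxy E-cyclodecenone, via potassium enolate 17 (not isolated)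
Conditions: KH, 18-crown-6, THF, 0 °C to rt; then −78 °C, 2-(phenylsulfonyl)-3-phenyloxaziridine; aq. NH4Cl
Reagents that add atoms: 2-(phenylsulfonyl)-3-phenyloxaziridine (O=S(=O)(c1ccccc1)N1OC1c1ccccc1)
Why: Anionic oxy-Cope rearrangement through a chair transition state with both alkenyl groups equatorial should transfer the ring stereocenter to C8 and give the E-alkene and a conformationally locked enolate, whose outer face is hydroxylated by the oxaziridine to set C10.

**Step 12**
Reactants: 18 C10-hydroxy E-cyclodecenone
Product: 19 C8,C10-diol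
Conditions: DDQ, CH2Cl2/pH 7 phosphate buffer, 0 °C
Reagents that add atoms: none
Why: Oxidative cleavage of the 4-methoxybenzyl ether should free the allylic C8 hydroxyl and leave the MOM ether, alkene and tertiary alcohol untouched.

**Step 13**
Reactants: 19 C8,C10-diol
Product: 20 C8 hydrogen malonate
Conditions: Meldrum's acid, toluene, 100 °C
Reagents that add atoms: Meldrum's acid (CC1(C)OC(=O)CC(=O)O1)
Why: Alcoholysis of Meldrum's acid with loss of acetone should give the malonic half ester at the secondary hydroxyl, the tertiary C10 hydroxyl being too hindered to compete.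

**Step 14**
Reactants: 20 C8 hydrogen malonate
Product: 21 cis-fused bis-lactone (rings A and B on C6–C7–C8)
Conditions: Mn(OAc)3·2H2O (2.5 equiv), Cu(OAc)2·H2O (0.2 equiv), degassed AcOH, 40 °C
Reagents that add atoms: none
Why: Mn(OAc)3 oxidizes the enolized hydrogen malonate to an electrophilic C11 radical that adds to C7 of the E C6=C7 alkene, and the resulting C6 radical is oxidized (organocopper intermediate from Cu(OAc)2) and captured by the C12 carboxyl, so C11–C7 and O–C6 form in one flask. The closest known reaction type is the trivalent-manganese-based oxidative free-radical cyclization–lactonization of unsaturated malonic half esters to fused bis-γ-lactones. Ring A (C8–O8–CO–C11–C7) closes 5-exo-trig, and ring B (O–C12–C11–C7–C6) closes by 5-exo attack of the carboxylate oxygen on the oxidized C6 center. C7 is set by the C8 stereocenter through the short ester tether: with the ring bond C8–C9 pseudo-equatorial in the chair-like transition state, C11 enters the peripheral alkene face syn to O8; C6 is set because the carboxyl is delivered from C11 on that same face, a syn addition to the E-alkene that gives the trans ring fusion; C11 is forced cis by the bicycle and is lost later. The step needs 5-exo rather than 6-endo closure and lactonization rather than oxidative elimination or ketone α-oxidation; the first is secured by the five-atom tether, the others by the carboxyl held next to C6 and by the much faster oxidation of the malonate.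

**Step 15**
Reactants: 21 cis-fused bis-lactone
Product: 23 α-methylene lactone C8,C10-diol, via ring-A-opened carboxylic acid 22 (not isolated)
Conditions: LiOH·H2O (1.05 equiv), THF/H2O, 0 °C; AcOH to pH 5; 37% aq. CH2O, Et2NH, 0 °C to rt; then NaOAc, AcOH, 50 °C
Reagents that add atoms: formaldehyde (C=O)
Why: Half-saponification should settle, by alkoxide translactonization, on the isomer that keeps ring B because only the freed C8 alkoxide is stabilized by the neighbouring C10 hydroxyl (syn-1,3-diol), and Mannich reaction of the malonic half acid with decarboxylative elimination then installs the exocyclic methylene.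

**Step 16**
Reactants: 23 α-methylene lactone C8,C10-diol
Product: 24 C8 angelate
Conditions: angelic acid, 2,4,6-trichlorobenzoyl chloride, Et3N, toluene, rt; then 23, 75 °C
Reagents that add atoms: angelic acid (C/C=C(/C)C(=O)O)
Why: Yamaguchi esterification through the mixed anhydride should acylate the secondary C8 hydroxyl without isomerizing the (Z)-angelate, the tertiary C10 hydroxyl being unreactive.

**Step 17**
Reactants: 24 C8 angelate
Product: 25 C10 acetate (C3 MOM ether of the target)
Conditions: Ac2O, 4-(dimethylamino)pyridine, Et3N, CH2Cl2, 35 °C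
Reagents that add atoms: acetic anhydride (CC(=O)OC(C)=O)
Why: Nucleophile-catalysed acylation of the tertiary α-ketol hydroxyl, the only free hydroxyl left, should give the acetate.

**Step 18**
Reactants: 25 C10 acetate
Product: 26 target compound
Conditions: Me2BBr, CH2Cl2, −78 °C; then aq. NaHCO3/THF
Reagents that add atoms: none
Why: Lewis-acid cleavage of the MOM acetal at low temperature and hydrolysis should free the C3 hydroxyl without touching the esters, the α-methylene lactone or the β-hydroxy ketone.

**Compound list**

1 | 2-methylanisole | COc1ccccc1C | starting material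
2 | 1-methoxy-2-methylcyclohexa-1,4-diene | COC1=C(C)CC=CC1 | intermediate
3 | 6-methylcyclohex-3-en-1-one (racemic) | CC1CC=CCC1=O | intermediate
4 | cis-6-methylcyclohex-3-en-1-ol (racemic; SMILES shows the 1S,6R enantiomer) | O[C@H]1CC=CC[C@H]1C | intermediate
5 | (1S,6R)-6-methylcyclohex-3-en-1-ol | O[C@H]1CC=CC[C@H]1C | intermediate
6 | (1R,3S,4R,6S)-4-methyl-7-oxabicyclo[4.1.0]heptan-3-ol (epoxide O, OH and CH3 all cis) | O1[C@@H]2C[C@H](O)[C@H](C)C[C@H]12 | intermediate
7 | (1R,3S,4R,6S)-3-(methoxymethoxy)-4-methyl-7-oxabicyclo[4.1.0]heptane (all cis) | O1[C@@H]2C[C@H](OCOC)[C@H](C)C[C@H]12 | intermediate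
8 | 4-methoxybenzyl alcohol | COc1ccc(CO)cc1 | starting material
9 | trichloroethylene | ClC=C(Cl)Cl | starting material
10 | 1-({[(E)-1,2-dichloroethenyl]oxy}methyl)-4-methoxybenzene | COc1ccc(CO/C(Cl)=C\Cl)cc1 | intermediate
11 | lithium [(4-methoxybenzyl)oxy]acetylide | [Li]C#COCc1ccc(OC)cc1 | intermediate
12 | diethyl{[(4-methoxybenzyl)oxy]ethynyl}alane | CC[Al](CC)C#COCc1ccc(OC)cc1 | intermediate
13 | 2-{[(4-methoxybenzyl)oxy]ethynyl}-5-(methoxymethoxy)-4-methylcyclohexan-1-ol; OH, OMOM and CH3 mutually cis, alkynyl trans to them | O[C@@H]1C[C@H](OCOC)[C@H](C)C[C@H]1C#COCc1ccc(OC)cc1 | intermediate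
14 | 2-{(E)-2-[(4-methoxybenzyl)oxy]ethenyl}-5-(methoxymethoxy)-4-methylcyclohexan-1-ol; same ring configuration as 13 | O[C@@H]1C[C@H](OCOC)[C@H](C)C[C@H]1/C=C/OCc1ccc(OC)cc1 | intermediate
15 | 2-{(E)-2-[(4-methoxybenzyl)oxy]ethenyl}-5-(methoxymethoxy)-4-methylcyclohexan-1-one; side chain trans to CH3, OMOM cis to CH3 | O=C1C[C@H](OCOC)[C@H](C)C[C@H]1/C=C/OCc1ccc(OC)cc1 | intermediate
16 | 2-{(E)-2-[(4-methoxybenzyl)oxy]ethenyl}-5-(methoxymethoxy)-4-methyl-1-(prop-1-en-2-yl)cyclohexan-1-ol; isopropenyl trans to the alkoxyvinyl group | C=C(C)[C@]1(O)C[C@H](OCOC)[C@H](C)C[C@H]1/C=C/OCc1ccc(OC)cc1 | intermediate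
17 | potassium C1(O)=C10 enolate of the (6E)-cyclodecenone, (3S,4R,8S) | [K+].[O-]/C1=C(/C)C[C@H](OCc2ccc(OC)cc2)/C=C/C[C@@H](C)[C@@H](OCOC)C1 | intermediate
18 | (3S,4R,8S,10R,6E)-10-hydroxy-8-[(4-methoxybenzyl)oxy]-3-(methoxymethoxy)-4,10-dimethylcyclodec-6-en-1-one (germacrane numbering) | O=C1C[C@H](OCOC)[C@H](C)C/C=C/[C@@H](OCc2ccc(OC)cc2)C[C@@]1(C)O | intermediate
19 | (3S,4R,8S,10R,6E)-8,10-dihydroxy-3-(methoxymethoxy)-4,10-dimethylcyclodec-6-en-1-one (germacrane numbering) | O=C1C[C@H](OCOC)[C@H](C)C/C=C/[C@@H](O)C[C@@]1(C)O | intermediate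
20 | C8 hydrogen malonate of 19 | O=C1C[C@H](OCOC)[C@H](C)C/C=C/[C@@H](OC(=O)CC(=O)O)C[C@@]1(C)O | intermediate
21 | bis-lactone: ring B (O6–C12) and ring A (O8) cis-fused at C7–C11, both trans-fused to the ten-membered ring; C10 OH, C3 OMOM; ring carbons configured as in the target | O=C1C[C@H](OCOC)[C@H](C)C[C@H]2OC(=O)[C@@H]3C(=O)O[C@@H](C[C@@]1(C)O)[C@H]23 | intermediate
22 | ring-A-opened acid: 6,12-lactone with C11 carboxylic acid (C11 epimers), free C8 and C10 hydroxyls | O=C1C[C@H](OCOC)[C@H](C)C[C@H]2OC(=O)C(C(=O)O)[C@@H]2[C@@H](O)C[C@@]1(C)O | intermediate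
23 | 8,10-dihydroxy-3-(methoxymethoxy)-1-oxogermacr-11(13)-en-6,12-olide, configured as in the target | C=C1C(=O)O[C@@H]2C[C@@H](C)[C@@H](OCOC)CC(=O)[C@](C)(O)C[C@H](O)[C@@H]12 | intermediate
24 | 8-angeloyloxy-10-hydroxy-3-(methoxymethoxy)-1-oxogermacr-11(13)-en-6,12-olide | C=C1C(=O)O[C@@H]2C[C@@H](C)[C@@H](OCOC)CC(=O)[C@](C)(O)C[C@H](OC(=O)/C(C)=C\C)[C@@H]12 | intermediate
25 | 10-acetoxy-8-angeloyloxy-3-(methoxymethoxy)-1-oxogermacr-11(13)-en-6,12-olide | C=C1C(=O)O[C@@H]2C[C@@H](C)[C@@H](OCOC)CC(=O)[C@](C)(OC(C)=O)C[C@H](OC(=O)/C(C)=C\C)[C@@H]12 | intermediate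
26 | (3S,4R,6R,7S,8S,10R)-10-acetoxy-8-angeloyloxy-3-hydroxy-1-oxogermacr-11(13)-en-6,12-olide | C=C1C(=O)O[C@@H]2C[C@@H](C)[C@@H](O)CC(=O)[C@](C)(OC(C)=O)C[C@H](OC(=O)/C(C)=C\C)[C@@H]12 | target

Total step count: 18. Longest linear sequence: 17 steps (steps 1–5 and 7–18, from 2-methylanisole).

**Steps most likely to fail**

Step 15. The two γ-lactones of 21 differ only in their remote surroundings, so hydroxide may open the wrong ring, or the mono-opened isomers may translactonize toward C8; either misplaces the free hydroxyl. The fallback sets out from 21 and returns at 23. Excess LiOH·H2O opens both lactones to the trihydroxy malonic acid F1. Mannich decarboxylative methylenation (CH2O, Et2NH, then NaOAc/AcOH) should give the α-methylene acid F2. Acid-catalysed lactonization (camphorsulfonic acid, toluene, molecular sieves) in the presence of PhB(OH)2 ties the syn-1,3-diol O8/O10 as a cyclic boronate, so only O6 can close the lactone, giving the boronate lactone F3. H2O2 in pH 7 buffer then removes the boronate to give 23.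

Step 14. The ester-tethered radical closes slowly, so intermolecular oxidation may compete, and the oxidized C6 center may undergo β-hydride elimination instead of carboxylate capture. The fallback sets out from 19 and returns at 21. Esterification of O8 with mono-tert-butyl malonate (dicyclohexylcarbodiimide, 4-(dimethylamino)pyridine) gives the mixed malonate F4. Iodination of its sodium enolate (NaH, N-iodosuccinimide, −78 °C) gives the iodomalonate F5. Iodine-atom-transfer 5-exo radical cyclization (Et3B, air, benzene) gives the C6 iodide F6. AgOSO2CF3 with 2,6-di-tert-butylpyridine then promotes displacement of iodide by the tert-butyl ester carbonyl with loss of isobutene, closing ring B to 21.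

Step 11. Proton transfer within the potassium enolate toward C2 can trigger β-elimination of the C3 alkoxy group, and a slow oxaziridine transfer can erode the facial control at C10. The fallback sets out from 16 and returns at 18. After the rearrangement the enolate is trapped at −78 °C with Me3SiCl and the silyl enol ether F7 is isolated. Rubottom oxidation under neutral conditions (dimethyldioxirane, acetone, −78 °C, then Bu4NF buffered with AcOH) on the same exposed face should give 18.

**Further compounds**

F1 | step 15 | trihydroxy malonic acid from double lactone opening of 21 (C6, C8, C10 hydroxyls; C7 bears CH(CO2H)2) | O=C1C[C@H](OCOC)[C@H](C)C[C@@H](O)[C@H](C(C(=O)O)C(=O)O)[C@@H](O)C[C@@]1(C)O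
F2 | step 15 | α-methylene acid: C7 bears C(=CH2)CO2H; C6, C8, C10 hydroxyls free | O=C1C[C@H](OCOC)[C@H](C)C[C@@H](O)[C@H](C(=C)C(=O)O)[C@@H](O)C[C@@]1(C)O
F3 | step 15 | 8,10-O-phenylboronate of 23 | C=C1C(=O)O[C@@H]2C[C@@H](C)[C@@H](OCOC)CC(=O)[C@@]3(C)C[C@H](OB(c4ccccc4)O3)[C@@H]12
F4 | step 14 | C8 tert-butyl malonate of 19 | O=C1C[C@H](OCOC)[C@H](C)C/C=C/[C@@H](OC(=O)CC(=O)OC(C)(C)C)C[C@@]1(C)O
F5 | step 14 | C8 tert-butyl iodomalonate of 19 (epimers at the iodinated carbon) | O=C1C[C@H](OCOC)[C@H](C)C/C=C/[C@@H](OC(=O)C(I)C(=O)OC(C)(C)C)C[C@@]1(C)O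
F6 | step 14 | ring-A lactone with C6 iodide and C11 tert-butyl ester (epimers at C6 and C11) | O=C1C[C@H](OCOC)[C@H](C)CC(I)[C@@H]2C(C(=O)OC(C)(C)C)C(=O)O[C@H]2C[C@@]1(C)O
F7 | step 11 | trimethylsilyl enol ether corresponding to enolate 17 | C[Si](C)(C)O/C1=C(/C)C[C@H](OCc2ccc(OC)cc2)/C=C/C[C@@H](C)[C@@H](OCOC)C1
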